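Everything rests on reading ring A as the dehydrogenated form of a 4,6-disubstituted cyclohexane-1,3-dione: the C2 and C4 hydroxyl carbons are the two carbonyls, C1 bears the propyl linker and C5 the 1,1-dimethylallyl group. One alkoxide-mediated Michael–Claisen annulation joins a 6-(chromen-6-yl)hexan-2-one to methyl 2-(1,1-dimethylallyl)acrylate, forming the C6–C1 and C3–C4 bonds and the six-membered ring while the quaternary carbon arrives ready-made. The ketone already carries the complete MOM-protected prenylchromene (ring B), built from 2-bromo-4,5-dihydroxybenzaldehyde so that each substituent position is fixed by the starting material. Silyl dienol ether formation, DDQ dehydrogenation and acid deprotection finish the synthesis.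

Key step: step 9

Remark: dione 16 is written as the diketo form although it should exist largely as its enol tautomers, and 2-bromo-4,5-dihydroxybenzaldehyde 5 and 6-bromohexan-2-one 12 are taken to be catalogue compounds.

Step 1
Reactants: 1 methyl 3,3-dimethylpent-4-enoate
Product: 4 methyl 3,3-dimethyl-2-methylidenepent-4-enoate, via Mannich base 2 (not isolated), via trimethylammonium iodide 3 (not isolated)
Conditions: LiN(i-Pr)2, THF, −78 °C; CH2=NMe2+ I−, −78 °C → rt; MeI, MeOH, rt; DBU, CH2Cl2, rt
Reagents that add atoms: N,N-dimethylmethyleneiminium iodide (Eschenmoser's salt), C=[N+](C)C.[I-]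
Why: The lithium ester enolate is aminomethylated by the iminium salt (Mannich reaction), and N-methylation followed by E1cB loss of trimethylamine should give the 2-methylidene ester (Eschenmoser methylenation), in which no stereocentre remains.

Step 2
Reactants: 5 2-bromo-4,5-dihydroxybenzaldehyde
Product: 6 2-bromo-5-hydroxy-4-(methoxymethoxy)benzaldehyde
Conditions: MOMCl (1.05 equiv), K2CO3, acetone, 0 °C → rt
Reagents that add atoms: chloromethyl methyl ether, COCCl
Why: The 4-hydroxyl para to the formyl group is much the more acidic and should be alkylated selectively under weak-base conditions (Williamson-type O-alkylation), which fixes which oxygen becomes the C8 hydroxyl of ring B.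

Step 3
Reactants: 6 2-bromo-5-hydroxy-4-(methoxymethoxy)benzaldehyde
Product: 7 2-bromo-4-(methoxymethoxy)-5-[(2-methylbut-3-yn-2-yl)oxy]benzaldehyde
Conditions: 3-chloro-3-methylbut-1-yne, DBU, CuCl2·2H2O (1 mol %), MeCN, 0 °C → rt
Reagents that add atoms: 3-chloro-3-methylbut-1-yne, C#CC(C)(C)Cl
Why: Copper-catalysed O-propargylation of the remaining phenol with the tertiary propargylic chloride should give the aryl 1,1-dimethylpropargyl ether without touching the aldehyde or the aryl bromide.

Step 4
Reactants: 7 2-bromo-4-(methoxymethoxy)-5-[(2-methylbut-3-yn-2-yl)oxy]benzaldehyde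
Product: 8 6-bromo-8-(methoxymethoxy)-2,2-dimethyl-2H-chromene-5-carbaldehyde
Conditions: PhNEt2, 180 °C
Reagents that add atoms: none
Why: Aromatic propargyl Claisen rearrangement to the only free ortho carbon, enolisation, 1,5-hydrogen shift and oxa-6π electrocyclisation should deliver the 2,2-dimethyl-2H-chromene, the other ortho position being blocked by the MOM ether so that the ring fusion is unambiguous.

Step 5
Reactants: 8 6-bromo-8-(methoxymethoxy)-2,2-dimethyl-2H-chromene-5-carbaldehyde
Product: 9 [6-bromo-8-(methoxymethoxy)-2,2-dimethyl-2H-chromen-5-yl]methanol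
Conditions: NaBH4, MeOH/THF, 0 °C
Reagents that add atoms: none
Why: Hydride reduction of the aryl aldehyde is chemoselective, since aryl bromide, MOM acetal and chromene alkene are inert to NaBH4.

Step 6
Reactants: 9 [6-bromo-8-(methoxymethoxy)-2,2-dimethyl-2H-chromen-5-yl]methanol
Product: 10 6-bromo-5-(bromomethyl)-8-(methoxymethoxy)-2,2-dimethyl-2H-chromene
Conditions: CBr4, PPh3, CH2Cl2, 0 °C
Reagents that add atoms: carbon tetrabromide, BrC(Br)(Br)Br
Why: The Appel reaction converts the electron-rich benzylic alcohol into the bromide under neutral conditions that spare the MOM acetal and the chromene; the bromide is used directly.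

Step 7
Reactants: 10 6-bromo-5-(bromomethyl)-8-(methoxymethoxy)-2,2-dimethyl-2H-chromene
Product: 11 6-bromo-8-(methoxymethoxy)-2,2-dimethyl-5-(3-methylbut-2-en-1-yl)-2H-chromene
Conditions: Me2C=CHMgBr, CuI (10 mol %), THF, −30 °C → 0 °C
Reagents that add atoms: (2-methylprop-1-en-1-yl)magnesium bromide, CC(C)=C[Mg]Br
Why: Copper-catalysed sp3–sp2 cross-coupling of the benzylic bromide with the alkenyl Grignard reagent (Kochi-type coupling) should build the prenyl group with its trisubstituted alkene already in place, while the aryl bromide does not react with the alkenylmagnesium reagent at this temperature.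

Step 8
Reactants: 11 6-bromo-8-(methoxymethoxy)-2,2-dimethyl-5-(3-methylbut-2-en-1-yl)-2H-chromene; 12 6-bromohexan-2-one
Product: 14 6-[8-(methoxymethoxy)-2,2-dimethyl-5-(3-methylbut-2-en-1-yl)-2H-chromen-6-yl]hexan-2-one, via (5-oxohexyl)zinc bromide 13 (not isolated)
Conditions: 12, Zn dust, LiCl, THF, 40 °C; then 11, Pd(OAc)2 (2 mol %), SPhos (4 mol %), THF, rt → 50 °C
Reagents that add atoms: none
Why: LiCl-promoted zinc insertion should give a primary alkylzinc bromide that tolerates its own ketone, and Negishi coupling with the aryl bromide forms the aryl–CH2 bond and delivers the free methyl ketone without a protecting group.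

Step 9
Reactants: 14 6-[8-(methoxymethoxy)-2,2-dimethyl-5-(3-methylbut-2-en-1-yl)-2H-chromen-6-yl]hexan-2-one; 4 methyl 3,3-dimethyl-2-methylidenepent-4-enoate
Product: 16 4-(2-methylbut-3-en-2-yl)-6-{3-[8-(methoxymethoxy)-2,2-dimethyl-5-(3-methylbut-2-en-1-yl)-2H-chromen-6-yl]propyl}cyclohexane-1,3-dione (mixture of diastereomers), via keto ester 15 (not isolated)
Conditions: KOt-Bu (2.2 equiv), THF, −10 °C → rt; AcOH quench
Reagents that add atoms: none
Why: Under equilibrating tert-butoxide the more substituted (C3) enolate of 14 should add to the unhindered CH2 terminus of acrylate 4 (Michael addition, ring A C6–C1 bond) to give keto ester 15, whose methyl-side enolate then attacks the ester carbonyl (intramolecular Claisen condensation, ring A C3–C4 bond) and expels methoxide. The closest known reaction type is the alkoxide-mediated consecutive Michael–Claisen synthesis of cyclohexane-1,3-diones from methyl ketones and acrylates. The ring closes in a 6-exo-trig mode, as an acyl substitution at an exocyclic carbonyl. The two new stereocentres (dione C4 and C6) are set without control, are epimerisable through the enol, and both become sp2 carbons on aromatisation. The step needs regioselective enolate use: the Michael addition is reversible, the internal enolate is the thermodynamically favoured one, and closure through the unhindered methyl carbon is the fastest Claisen pathway, made irreversible by deprotonation of the dione. The MOM acetal, chromene and prenyl group are inert to alkoxide.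

Step 10
Reactants: 16 4-(2-methylbut-3-en-2-yl)-6-{3-[8-(methoxymethoxy)-2,2-dimethyl-5-(3-methylbut-2-en-1-yl)-2H-chromen-6-yl]propyl}cyclohexane-1,3-dione
Product: 18 6-{3-[5-(2-methylbut-3-en-2-yl)-2,4-bis(triethylsilyloxy)phenyl]propyl}-8-(methoxymethoxy)-2,2-dimethyl-5-(3-methylbut-2-en-1-yl)-2H-chromene, via bis(triethylsilyl) dienol ether 17 (not isolated)
Conditions: Et3SiOTf (2.5 equiv), Et3N (4 equiv), CH2Cl2, 0 °C → rt; aqueous NaHCO3 work-up; then DDQ (1.05 equiv), 2,4,6-collidine, CH2Cl2, 0 °C
Reagents that add atoms: triethylsilyl trifluoromethanesulfonate, CC[Si](CC)(CC)OS(=O)(=O)C(F)(F)F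
Why: Soft enolisation with silyl triflate and amine should convert the dione, through a common 1,3-bis(silyloxy)allyl cation, into the bis(silyl) dienol ether (either diene regioisomer leads to the same arene), and DDQ dehydrogenation of this very electron-rich silyl dienol ether (hydride abstraction from the ring CH2, then proton loss) aromatises ring A at 0 °C, where chromene, prenyl group and MOM acetal should not be attacked.

Step 11
Reactants: 18 6-{3-[5-(2-methylbut-3-en-2-yl)-2,4-bis(triethylsilyloxy)phenyl]propyl}-8-(methoxymethoxy)-2,2-dimethyl-5-(3-methylbut-2-en-1-yl)-2H-chromene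
Product: 19 kazinol K, 4-{3-[8-hydroxy-2,2-dimethyl-5-(3-methylbut-2-en-1-yl)-2H-chromen-6-yl]propyl}-6-(2-methylbut-3-en-2-yl)benzene-1,3-diol
Conditions: 3 M aq. HCl, MeOH/THF, rt
Reagents that add atoms: none
Why: Acid-catalysed methanolysis should cleave the two aryl silyl ethers and the MOM acetal in one operation (global deprotection), dilute acid at room temperature being mild enough to leave the chromene, the prenyl group and the 1,1-dimethylallyl group untouched.

Compound list

1 | methyl 3,3-dimethylpent-4-enoate | COC(=O)CC(C)(C)C=C | starting material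
2 | methyl 2-[(dimethylamino)methyl]-3,3-dimethylpent-4-enoate (racemic) | COC(=O)C(CN(C)C)C(C)(C)C=C | intermediate
3 | [2-(methoxycarbonyl)-3,3-dimethylpent-4-en-1-yl]trimethylammonium iodide (racemic) | COC(=O)C(C[N+](C)(C)C)C(C)(C)C=C.[I-] | intermediate
4 | methyl 3,3-dimethyl-2-methylidenepent-4-enoate | C=CC(C)(C)C(=C)C(=O)OC | intermediate
5 | 2-bromo-4,5-dihydroxybenzaldehyde | O=Cc1cc(O)c(O)cc1Br | starting material
6 | 2-bromo-5-hydroxy-4-(methoxymethoxy)benzaldehyde | O=Cc1cc(O)c(OCOC)cc1Br | intermediate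
7 | 2-bromo-4-(methoxymethoxy)-5-[(2-methylbut-3-yn-2-yl)oxy]benzaldehyde | O=Cc1cc(OC(C)(C)C#C)c(OCOC)cc1Br | intermediate
8 | 6-bromo-8-(methoxymethoxy)-2,2-dimethyl-2H-chromene-5-carbaldehyde | O=Cc1c(Br)cc(OCOC)c2OC(C)(C)C=Cc12 | intermediate
9 | [6-bromo-8-(methoxymethoxy)-2,2-dimethyl-2H-chromen-5-yl]methanol | OCc1c(Br)cc(OCOC)c2OC(C)(C)C=Cc12 | intermediate
10 | 6-bromo-5-(bromomethyl)-8-(methoxymethoxy)-2,2-dimethyl-2H-chromene | BrCc1c(Br)cc(OCOC)c2OC(C)(C)C=Cc12 | intermediate
11 | 6-bromo-8-(methoxymethoxy)-2,2-dimethyl-5-(3-methylbut-2-en-1-yl)-2H-chromene | CC(C)=CCc1c(Br)cc(OCOC)c2OC(C)(C)C=Cc12 | intermediate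
12 | 6-bromohexan-2-one | CC(=O)CCCCBr | starting material
13 | (5-oxohexyl)zinc bromide | CC(=O)CCCC[Zn]Br | intermediate
14 | 6-[8-(methoxymethoxy)-2,2-dimethyl-5-(3-methylbut-2-en-1-yl)-2H-chromen-6-yl]hexan-2-one | CC(=O)CCCCc1cc(OCOC)c2OC(C)(C)C=Cc2c1CC=C(C)C | intermediate
15 | methyl 4-acetyl-7-[8-(methoxymethoxy)-2,2-dimethyl-5-(3-methylbut-2-en-1-yl)-2H-chromen-6-yl]-2-(2-methylbut-3-en-2-yl)heptanoate (mixture of diastereomers, each racemic) | COC(=O)C(CC(CCCc1cc(OCOC)c2OC(C)(C)C=Cc2c1CC=C(C)C)C(C)=O)C(C)(C)C=C | intermediate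
16 | 4-(2-methylbut-3-en-2-yl)-6-{3-[8-(methoxymethoxy)-2,2-dimethyl-5-(3-methylbut-2-en-1-yl)-2H-chromen-6-yl]propyl}cyclohexane-1,3-dione (cis/trans mixture, each racemic) | O=C1CC(=O)C(C(C)(C)C=C)CC1CCCc2cc(OCOC)c3OC(C)(C)C=Cc3c2CC=C(C)C | intermediate
17 | 6-{3-[5-(2-methylbut-3-en-2-yl)-2,4-bis(triethylsilyloxy)cyclohexa-1,3-dien-1-yl]propyl}-8-(methoxymethoxy)-2,2-dimethyl-5-(3-methylbut-2-en-1-yl)-2H-chromene (racemic) | CC[Si](CC)(CC)OC1=CC(O[Si](CC)(CC)CC)=C(CCCc2cc(OCOC)c3OC(C)(C)C=Cc3c2CC=C(C)C)CC1C(C)(C)C=C | intermediate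
18 | 6-{3-[5-(2-methylbut-3-en-2-yl)-2,4-bis(triethylsilyloxy)phenyl]propyl}-8-(methoxymethoxy)-2,2-dimethyl-5-(3-methylbut-2-en-1-yl)-2H-chromene | C=CC(C)(C)c1cc(CCCc2cc(OCOC)c3OC(C)(C)C=Cc3c2CC=C(C)C)c(O[Si](CC)(CC)CC)cc1O[Si](CC)(CC)CC | intermediate
19 | kazinol K, 4-{3-[8-hydroxy-2,2-dimethyl-5-(3-methylbut-2-en-1-yl)-2H-chromen-6-yl]propyl}-6-(2-methylbut-3-en-2-yl)benzene-1,3-diol (no stereocentre) | C=CC(C)(C)c1cc(CCCc2cc(O)c3c(c2CC=C(C)C)C=CC(C)(C)O3)c(O)cc1O | target

Total step count: 11 steps.
Longest linear sequence: 10 steps (5 to 19, steps 2 to 11); the acrylate branch (step 1) joins at step 9.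

Steps most likely to fail

Step 9. The risk is enolate use at the wrong site (Michael addition from the methyl side, leading to the 2-alkyl dione series), or a Claisen closure that stalls at the ester next to the quaternary carbon while retro-Michael cleavage returns the components. The fallback separates the two bond formations and fixes the enolate regiochemistry beforehand. It sets out from ketone 14, which under equilibrating conditions (Me3SiCl, Et3N, DMF, 80 °C) should give its more substituted silyl enol ether, trimethyl({6-[8-(methoxymethoxy)-2,2-dimethyl-5-(3-methylbut-2-en-1-yl)-2H-chromen-6-yl]hex-2-en-2-yl}oxy)silane F1. MeLi (THF, −78 °C) releases the regiodefined enolate, lithium 6-[8-(methoxymethoxy)-2,2-dimethyl-5-(3-methylbut-2-en-1-yl)-2H-chromen-6-yl]hex-2-en-2-olate F2, which undergoes Michael addition to acrylate 4 to give keto ester 15, isolated this time. A separate Claisen cyclisation (KOt-Bu, THF, 0 °C → rt) then comes back to the route at dione 16.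

Step 10. The risk is incomplete double silylation, or hydride abstraction by DDQ at the benzylic and allylic CH2 groups of ring B in competition with aromatisation. The fallback introduces the unsaturation by selenoxide elimination instead of hydride abstraction. It sets out from dione 16, which is silylated to diene 17 as before. PhSeCl (CH2Cl2, −78 °C) should selenenylate the diene terminus to give 6-{3-[8-(methoxymethoxy)-2,2-dimethyl-5-(3-methylbut-2-en-1-yl)-2H-chromen-6-yl]propyl}-4-(2-methylbut-3-en-2-yl)-6-(phenylselanyl)-3-(triethylsilyloxy)cyclohex-2-en-1-one F3. NaIO4 (NaHCO3, THF/H2O, 0 °C → rt) oxidises it to 6-{3-[8-(methoxymethoxy)-2,2-dimethyl-5-(3-methylbut-2-en-1-yl)-2H-chromen-6-yl]propyl}-4-(2-methylbut-3-en-2-yl)-6-(phenylseleninyl)-3-(triethylsilyloxy)cyclohex-2-en-1-one F4. Syn-elimination and tautomerisation of F4 should give 2-{3-[8-(methoxymethoxy)-2,2-dimethyl-5-(3-methylbut-2-en-1-yl)-2H-chromen-6-yl]propyl}-4-(2-methylbut-3-en-2-yl)-5-(triethylsilyloxy)phenol F5. The conditions of step 11 convert F5 directly into target 19, where the fallback rejoins the route.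

Step 8. The risk is sluggish zinc insertion, protonation or self-condensation of the keto-alkylzinc reagent, or slow oxidative addition into the hindered, electron-rich aryl bromide. The fallback brings the chain in ketal-protected form by B-alkyl Suzuki–Miyaura coupling. Hex-5-en-2-one is ketalised (ethylene glycol, TsOH, benzene, reflux) to 2-(but-3-en-1-yl)-2-methyl-1,3-dioxolane F6 and hydroborated (9-BBN, THF, rt) to 9-[4-(2-methyl-1,3-dioxolan-2-yl)butyl]-9-borabicyclo[3.3.1]nonane F7. The fallback then sets out from bromide 11, which is coupled with F7 [PdCl2(dppf), K3PO4, THF/DMF/H2O, 60 °C] to give 8-(methoxymethoxy)-2,2-dimethyl-6-[4-(2-methyl-1,3-dioxolan-2-yl)butyl]-5-(3-methylbut-2-en-1-yl)-2H-chromene F8. PPTS (acetone/H2O, 50 °C) removes the ketal and comes back to the route at ketone 14.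

Further compounds

F1 | step 9 | trimethyl({6-[8-(methoxymethoxy)-2,2-dimethyl-5-(3-methylbut-2-en-1-yl)-2H-chromen-6-yl]hex-2-en-2-yl}oxy)silane (E/Z mixture) | CC(O[Si](C)(C)C)=CCCCc1cc(OCOC)c2OC(C)(C)C=Cc2c1CC=C(C)C
F2 | step 9 | lithium 6-[8-(methoxymethoxy)-2,2-dimethyl-5-(3-methylbut-2-en-1-yl)-2H-chromen-6-yl]hex-2-en-2-olate | [Li+].CC([O-])=CCCCc1cc(OCOC)c2OC(C)(C)C=Cc2c1CC=C(C)C
F3 | step 10 | 6-{3-[8-(methoxymethoxy)-2,2-dimethyl-5-(3-methylbut-2-en-1-yl)-2H-chromen-6-yl]propyl}-4-(2-methylbut-3-en-2-yl)-6-(phenylselanyl)-3-(triethylsilyloxy)cyclohex-2-en-1-one (mixture of diastereomers) | O=C1C=C(O[Si](CC)(CC)CC)C(C(C)(C)C=C)CC1(CCCc2cc(OCOC)c3OC(C)(C)C=Cc3c2CC=C(C)C)[Se]c4ccccc4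
F4 | step 10 | 6-{3-[8-(methoxymethoxy)-2,2-dimethyl-5-(3-methylbut-2-en-1-yl)-2H-chromen-6-yl]propyl}-4-(2-methylbut-3-en-2-yl)-6-(phenylseleninyl)-3-(triethylsilyloxy)cyclohex-2-en-1-one (mixture of diastereomers) | O=C1C=C(O[Si](CC)(CC)CC)C(C(C)(C)C=C)CC1(CCCc2cc(OCOC)c3OC(C)(C)C=Cc3c2CC=C(C)C)[Se](=O)c4ccccc4
F5 | step 10 | 2-{3-[8-(methoxymethoxy)-2,2-dimethyl-5-(3-methylbut-2-en-1-yl)-2H-chromen-6-yl]propyl}-4-(2-methylbut-3-en-2-yl)-5-(triethylsilyloxy)phenol | C=CC(C)(C)c1cc(CCCc2cc(OCOC)c3OC(C)(C)C=Cc3c2CC=C(C)C)c(O)cc1O[Si](CC)(CC)CC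
F6 | step 8 | 2-(but-3-en-1-yl)-2-methyl-1,3-dioxolane | CC1(CCC=C)OCCO1
F7 | step 8 | 9-[4-(2-methyl-1,3-dioxolan-2-yl)butyl]-9-borabicyclo[3.3.1]nonane | CC1(CCCCB2C3CCCC2CCC3)OCCO1
F8 | step 8 | 8-(methoxymethoxy)-2,2-dimethyl-6-[4-(2-methyl-1,3-dioxolan-2-yl)butyl]-5-(3-methylbut-2-en-1-yl)-2H-chromene | CC1(CCCCc2cc(OCOC)c3OC(C)(C)C=Cc3c2CC=C(C)C)OCCO1
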